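## The problem

The target is a germacra-1(10),4,7(11)-trien-6α,12-olide: a ten-membered carbocycle (C1–C10) fused through C6–C7 to a butenolide whose C7=C11 bond is tetrasubstituted, with an acetate on C2, a methacrylate on C8 and an acetoxymethyl group (C13) on C11. The carbocycle holds two E-configured trisubstituted olefins, C1=C10 and C4=C5, and closing such a ring from a chain costs strain and entropy and leaves the olefin geometry open. There are three stereocentres: C6 (R) and C8 (S) flank the flat butenolide, and C2 (R) lies across the ring. In a rigid bicyclic precursor the ring system can steer reagents at C8, but neither C6 nor C8 can be trusted to control the remote C2 in a flexible ten-membered ring, so C2 needs reagent control. The sensitive groups are the 1,5-diene (acid-induced transannular cyclisation, Cope rearrangement), the γ-hydrogens at C6 and C8 of the butenolide (epimerisation, furan formation), the polymerisable methacrylate, and three esters that must be told apart. The enabling feature is that C5 and C10 face each other 1,6 across the two olefins, so that joining them gives the eudesmane decalin of santonin, with the same C6 configuration. Conversely, a ring-A diene C1=C2–C3=C4 bearing oxygen on C2 is a six-electron system whose opening gives both olefins and the C2 oxygen.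

## Retrosynthesis

**C2–O and C2–H.** The acetyl group of target 22 is removed to alcohol 21, and the C2–H bond is cut back to dienone 20. Setting C2 last, by a catalyst-controlled reduction of an enone, avoids carrying a remote stereocentre through the route. The forward steps must reduce one ketone beside a butenolide and three esters and must not isomerise the C3 methylene, which sits between the carbonyl and C4=C5.

**C5–C10 (key disconnection).** Dienone 20 is the hydrolysis product of silyloxy triene 19, and 19 is traced to the bicyclic silyloxy diene 18 by joining C5 to C10. Against any cut that closes the ten-membered ring from a chain, this one needs no dilution, fixes both olefin geometries through the ring fusion, and turns the target into a decalin. The forward step must excite only the ring-A diene, open it at low temperature, and allow the labile triene to be discharged to the ketone before it recloses thermally.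

**O–Si and C8–O(acyl).** Diene 18 comes from enone 17 by enolisation toward C1. Enone 17 comes from the 8β-alcohol 15 and methacrylic acid 16 by esterification with inversion. Acylating before the enolisation keeps the sensitive dienol ether out of all further chemistry. The forward steps must invert a hindered allylic alcohol and enolise a ketone in the presence of the γ-acidic butenolide.

**C8–O and C7=C11.** Alcohol 15 is cut at C8–O to butenolide 14, whose only allylic methylene is C8. The C7=C11 bond of 14 is traced to the tertiary alcohol 12 by dehydration. Keeping the 11-hydroxy-13-acetoxy lactone as a latent butenolide lets the γ-acidity appear late. The forward steps must hydroxylate C8 in preference to the positions around the ring-A enone, and eliminate toward C7.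

**Ring A.** The C2 carbonyl of 12 is removed to olefin 11. The C3=C4 bond and the 5α-hydrogen of 11 are traced to allylic alcohol 8 by a reductive 1,3-transposition, and 8 to enone 7 and dienone 6 by reduction. This moves the ring-A oxygen from C3 (santonin) to C2 in four operations and sets the trans ring fusion that the key step depends on. The forward transposition must deliver hydrogen to the α face of C5.

**C13–O.** The 11,13-diol monoacetate 6 is cut back through diol 5 and methylene lactone 4 to selenide 2 and α-santonin 1. This is done first because the dienone of santonin has no α-hydrogen and reacts only sluggishly with the electrophilic oxidant, so the only strong-base step and the dihydroxylation meet no competing ring-A function.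

## Roads not taken

Alternative 1: Carbonylative closure of both rings. The cut removes C6–C7, C11–C12 and C12–O together. Acyclic ynal A2 (C6 aldehyde conjugated to C4=C5, C7≡C11 alkyne) would combine with CO under Ru3(CO)12 or Mo(CO)6 to give the tris-silylated bicyclic core A1.
- Merits: it is the most convergent plan, it builds the butenolide in the ring-forming event, and A2 can be assembled from small fragments with catalytic asymmetric steps for C2 and C8.
- Weak points: this carbonylative yne–aldehyde cyclisation is established for five- and six-membered rings formed through short tethers. Here the metallacycle must span a seven-atom tether and create a ten-membered ring with two E olefins, against alkyne oligomerisation and decarbonylation of the enal. C6 would be set in the closure with only remote control. The three silyl ethers of A1 then need stepwise exchange for three different esters.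
- Comparison: if the cyclisation worked, A1 would be reached in fewer linear steps and would serve analogues better. The chosen plan sets against this a ring-forming event that is a unimolecular bond cleavage with predictable geometry, and a C6 centre and carbon skeleton that are bought.

Alternative 2: Electroreductive closure of C9–C10. The cut is the sp3–sp2 bond C9–C10. The N-acyloxyphthalimide A4, which also carries the C10 alkenyl iodide, would be reduced at a cathode with NiBr2(dme) and 4,4′-di-tert-butyl-2,2′-bipyridine to give the protected core A3.
- Merits: the conditions are mild and base-free, the alkenyl iodide geometry passes into the C1=C10 olefin, and the butenolide with C6 and C8 is in place before ring closure.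
- Weak points: the precedent is intermolecular. In a slow ten-membered closure the primary C9 radical can be reduced, dimerise or add to the butenolide, and the organonickel stage has a β-alkoxy group at C8. A4 needs C2, C6 and C8 set by three separate operations, and the 4-methoxybenzyl and silyl groups add exchange steps.
- Comparison: this road is more modular. The chosen plan avoids any macrocyclisation and any acyclic olefin synthesis, at the price of a longer linear sequence.

Alternative 3: Nozaki–Hiyama–Kishi closure of C7–C8. The cut is C7–C8. The β-bromobutenolide aldehyde A6 would cyclise under stoichiometric CrCl2 with catalytic NiCl2 to the ten-membered butenolide A5 with a free C8 alcohol.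
- Merits: of the three, this ring-closing reaction has the best record for strained medium rings, it tolerates esters, and it delivers the C8 alcohol ready for acylation. A wrong C8 epimer could be corrected by the same inversion used in step 11.
- Weak points: the aldehyde of A6 is β,γ-unsaturated, with hydrogens between the carbonyl and C10=C1 that invite isomerisation. The C8 configuration would depend on the conformation of a forming ten-membered ring. High dilution and excess divalent chromium are needed, and both E olefins and C2 and C6 must be made in the open chain.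
- Comparison: in the reliability of the ring-closing event this road is at least equal to the chosen one, and it reaches the C8 alcohol directly where the chosen route spends steps 10 and 11. The chosen plan sets against this that the two olefin geometries and C6 come from the starting material and the ring fusion, and that no dilution step is needed.

Key step: step 13

Assumption: the SeO2 hydroxylation in step 10 is taken to deliver the axial 8β-alcohol (ene reaction through the axial allylic hydrogen), so the ester is introduced with inversion in step 11.

## Route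

Step 1
Reactants: 1 α-santonin
Product: 2 11β-(phenylselanyl)santonin (selenium β, C13 methyl α)
Conditions: LiN(iPr)2, THF, −78 °C; then PhSeCl, −78 → −40 °C
Reagents that add atoms: benzeneselenenyl chloride, Cl[Se]c1ccccc1
Why: Lactone α-selenenylation; the dienone has no α-hydrogen, so the amide base removes H11, and electrophiles enter the enolates of trans-fused 6α,12-olides from the β face, placing selenium trans to H7.

Step 2
Reactants: 2 11β-(phenylselanyl)santonin
Product: 4 11,13-dehydrosantonin (3-oxoeudesma-1,4,11(13)-trien-6α,12-olide), via selenoxide 3 (not isolated)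
Conditions: H2O2 (30% aq), AcOH (cat.), THF, 0 °C → rt
Reagents that add atoms: hydrogen peroxide, OO (its oxygen appears only in intermediate 3)
Why: Selenoxide syn-elimination; with selenium trans to H7 only the C13 hydrogens are syn, so the exocyclic α-methylene lactone should form, the standard entry to 11(13)-enes in santonin-type lactones.

Step 3
Reactants: 4 11,13-dehydrosantonin
Product: 5 11β,13-dihydroxy-3-oxoeudesma-1,4-dien-6α,12-olide
Conditions: OsO4 (cat.), N-methylmorpholine N-oxide, acetone–H2O, rt
Reagents that add atoms: OsO4, O=[Os](=O)(=O)=O (transfers both oxygens and is re-formed); N-methylmorpholine N-oxide, C[N+]1([O-])CCOCC1; water, O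
Why: Upjohn syn-dihydroxylation; the exocyclic 1,1-disubstituted olefin is the accessible alkene, the cross-conjugated dienone olefins being sluggish toward OsO4 as in 1,4-dien-3-one steroids; attack on the β face, as in step 1, gives the 11β-alcohol, a centre that is removed again in step 9.

Step 4
Reactants: 5 11β,13-dihydroxy-3-oxoeudesma-1,4-dien-6α,12-olide
Product: 6 13-acetoxy-11β-hydroxy-3-oxoeudesma-1,4-dien-6α,12-olide
Conditions: Ac2O, pyridine, 4-(dimethylamino)pyridine (cat.), CH2Cl2, 0 °C
Reagents that add atoms: acetic anhydride, CC(=O)OC(C)=O
Why: Selective acylation; the primary alcohol reacts while the tertiary α-hydroxy-lactone alcohol stays free as the latent C7=C11 olefin.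

Step 5
Reactants: 6 13-acetoxy-11β-hydroxy-3-oxoeudesma-1,4-dien-6α,12-olide
Product: 7 13-acetoxy-11β-hydroxy-3-oxoeudesm-4-en-6α,12-olide
Conditions: H2 (1 atm), RhCl(PPh3)3 (cat.), benzene–EtOH, rt
Reagents that add atoms: none
Why: Homogeneous hydrogenation; RhCl(PPh3)3 saturates only the disubstituted C1=C2 bond of the cross-conjugated dienone and leaves the tetrasubstituted C4=C5 bond, as known for santonin itself.

Step 6
Reactants: 7 13-acetoxy-11β-hydroxy-3-oxoeudesm-4-en-6α,12-olide
Product: 8 13-acetoxy-3β,11β-dihydroxyeudesm-4-en-6α,12-olide
Conditions: NaBH4, CeCl3·7H2O, MeOH, −40 → −20 °C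
Reagents that add atoms: none
Why: Luche 1,2-reduction; hydride adds to C3 from the α face, anti to the angular methyl group, giving the quasi-equatorial 3β-allylic alcohol, while lactone and acetate are untouched.

Step 7
Reactants: 8 13-acetoxy-3β,11β-dihydroxyeudesm-4-en-6α,12-olide
Product: 11 13-acetoxy-11β-hydroxy-5αH-eudesm-3-en-6α,12-olide, via sulfonylhydrazine adduct 9 (not isolated), via allylic diazene 10 (not isolated)
Conditions: 2-nitrobenzenesulfonohydrazide, PPh3, diethyl azodicarboxylate, THF, −30 °C; then 23 °C
Reagents that add atoms: 2-nitrobenzenesulfonohydrazide, NNS(=O)(=O)c1ccccc1[N+](=O)[O-] (its atoms appear only in intermediates 9 and 10)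
Why: Myers reductive 1,3-transposition; Mitsunobu displacement with inversion puts nitrogen on the α face of C3, loss of sulfinate gives the monoalkyl diazene, and its retro-ene loss of N2 transfers hydrogen suprafacially to the α face of C5 while the olefin moves to C3=C4 and ring A stays six-membered (C10–C1H2–C2H2–C3H=C4(CH3)–C5H); this sets the trans ring fusion (5α-H) needed in step 13, and the tertiary alcohol does not enter the Mitsunobu activation.

Step 8
Reactants: 11 13-acetoxy-11β-hydroxy-5αH-eudesm-3-en-6α,12-olide
Product: 12 13-acetoxy-11β-hydroxy-2-oxo-5αH-eudesm-3-en-6α,12-olide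
Conditions: CrO3, 3,5-dimethylpyrazole, CH2Cl2, −20 °C
Reagents that add atoms: chromium trioxide, O=[Cr](=O)=O
Why: Allylic oxidation with the CrO3–3,5-dimethylpyrazole complex; the ring methylene C2 next to the olefinic C3–H is oxidised in preference to the C4 methyl group and the hindered tertiary C5–H, as in the 5-ene to 7-ketone oxidation of steroids; the tertiary alcohol and the esters are inert.

Step 9
Reactants: 12 13-acetoxy-11β-hydroxy-2-oxo-5αH-eudesm-3-en-6α,12-olide
Product: 14 13-acetoxy-2-oxo-5αH-eudesma-3,7(11)-dien-6α,12-olide, via chlorosulfite 13 (not isolated)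
Conditions: SOCl2, pyridine, CH2Cl2, −10 → 0 °C
Reagents that add atoms: thionyl chloride, O=S(Cl)Cl (its atoms appear only in intermediate 13)
Why: Dehydration of a tertiary alcohol by anti-E2 elimination; the 11β leaving group is antiperiplanar to the axial H7α, and loss of this hydrogen gives the conjugated tetrasubstituted butenolide, whereas loss of an acetoxymethyl hydrogen would give a less substituted enol acetate.

Step 10
Reactants: 14 13-acetoxy-2-oxo-5αH-eudesma-3,7(11)-dien-6α,12-olide
Product: 15 13-acetoxy-8β-hydroxy-2-oxo-5αH-eudesma-3,7(11)-dien-6α,12-olide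
Conditions: SeO2, 1,4-dioxane, 80 °C
Reagents that add atoms: selenium dioxide, O=[Se]=O
Why: SeO2 allylic hydroxylation (ene reaction followed by [2,3]-sigmatropic shift); the tetrasubstituted butenolide olefin is the more electron-rich of the two conjugated alkenes and offers the only allylic methylene (C8), whereas the ring-A enone has only a methyl group and a hindered methine in γ-position and a neopentyl, slowly enolising methylene at C1; the axial 8β-hydrogen is the one aligned with the π system, so oxygen should arrive on the β face.

Step 11
Reactants: 15 13-acetoxy-8β-hydroxy-2-oxo-5αH-eudesma-3,7(11)-dien-6α,12-olide; 16 methacrylic acid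
Product: 17 13-acetoxy-8α-methacryloyloxy-2-oxo-5αH-eudesma-3,7(11)-dien-6α,12-olide
Conditions: PPh3, diisopropyl azodicarboxylate, THF, 0 °C → rt (trace of 2,6-di-tert-butyl-4-methylphenol)
Reagents that add atoms: methacrylic acid (16), C=C(C)C(=O)O
Why: Mitsunobu esterification with inversion; the carboxylate attacks C8 from the α face on an equatorial trajectory, away from the axial C10 methyl group, and turns the 8β-alcohol into the 8α-ester (S at C8); the near-neutral conditions spare the γ-hydrogens of the butenolide.

Step 12
Reactants: 17 13-acetoxy-8α-methacryloyloxy-2-oxo-5αH-eudesma-3,7(11)-dien-6α,12-olide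
Product: 18 13-acetoxy-8α-methacryloyloxy-2-triethylsilyloxy-5αH-eudesma-1,3,7(11)-trien-6α,12-olide
Conditions: Et3SiOTf (1.1 equiv), Et3N, CH2Cl2, −78 °C; cold non-acidic work-up
Reagents that add atoms: triethylsilyl trifluoromethanesulfonate, CC[Si](CC)(CC)OS(=O)(=O)C(F)(F)F
Why: Soft enolisation; the enone oxygen is the most Lewis-basic carbonyl and is silylated first, and Et3N then removes the α′ hydrogen at C1 under kinetic control to give the cross-conjugated 2-silyloxy-1,3-diene; one equivalent at −78 °C is meant to leave the less basic butenolide untouched, since its silylation would form a 2-silyloxyfuran and erase C6.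

Step 13
Reactants: 18 13-acetoxy-8α-methacryloyloxy-2-triethylsilyloxy-5αH-eudesma-1,3,7(11)-trien-6α,12-olide
Product: 19 13-acetoxy-8α-methacryloyloxy-2-triethylsilyloxygermacra-1(10),2,4,7(11)-tetraen-6α,12-olide
Conditions: hν (300 nm lamps, Pyrex), degassed THF–pentane, −78 °C; the cold solution is used directly in step 14
Reagents that add atoms: none
Why: Photochemical 6π electrocyclic ring opening: π,π* excitation of the ring-A 2-silyloxy-1,3-diene, expected to absorb well beyond the butenolide, methacrylate and acetate chromophores, cleaves the C5–C10 σ bond in the conrotatory sense. The closest known reaction type is the low-temperature photochemical opening of trans-fused eudesma-1,3-dienes from santonin to cyclodeca-1,3,5-trienes, with the provitamin D to previtamin D conversion as the general model. No ring is closed by bond formation; the ten-membered ring is released when the bond shared by rings A and B breaks, so no dilution is needed. No stereocentre is formed: C5 and C10 become sp2 and C6 and C8 are not touched. The selectivity required is olefin geometry, and the trans ring fusion secures it: with H5 and the C10 methyl group trans, conrotation turns the two ring-B arms (C6 and C9) outward and gives both new trisubstituted olefins as E, while C2=C3 keeps the cis ring geometry it had in ring A (C1 and C4 cis). Irradiation at the long-wavelength edge should favour the triene in the photostationary mixture, because the twisted triene is expected to absorb at shorter wavelength than the planar homoannular diene. At −78 °C the thermal disrotatory reclosure, which would lead to a cis-fused diene, is suppressed, and the silyl enol ether stores the C2 oxygen for step 14. Unopened 18 returns as enone 17 after step 14 and can be recycled.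

Step 14
Reactants: 19 13-acetoxy-8α-methacryloyloxy-2-triethylsilyloxygermacra-1(10),2,4,7(11)-tetraen-6α,12-olide
Product: 20 13-acetoxy-8α-methacryloyloxy-2-oxogermacra-1(10)E,4E,7(11)-trien-6α,12-olide
Conditions: Bu4NF, AcOH (slight excess over fluoride), THF, added to the cold photolysate, −78 → −40 °C
Reagents that add atoms: none
Why: Buffered protodesilylation of a silyl enol ether; fluoride releases the enolate, which acetic acid protonates kinetically at C3, giving the C2 ketone conjugated to C1=C10 and keeping C4=C5 out of conjugation; the low temperature and the absence of free base are meant to prevent reclosure and migration of the C4=C5 bond.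

Step 15
Reactants: 20 13-acetoxy-8α-methacryloyloxy-2-oxogermacra-1(10)E,4E,7(11)-trien-6α,12-olide
Product: 21 (2R)-13-acetoxy-2-hydroxy-8α-methacryloyloxygermacra-1(10)E,4E,7(11)-trien-6α,12-olide
Conditions: (S)-1-methyl-3,3-diphenyl-tetrahydro-1H,3H-pyrrolo[1,2-c][1,3,2]oxazaborole ((S)-Me-CBS), catecholborane, toluene–CH2Cl2, −78 °C
Reagents that add atoms: none
Why: Corey–Bakshi–Shibata reduction; the C1=C10 alkenyl group acts as the large substituent and the C3 methylene as the small one, so the (S)-catalyst should deliver hydride to the face that gives the (R)-allylic alcohol, and catecholborane at −78 °C reduces neither the esters and the butenolide nor the olefins.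

Step 16
Reactants: 21 (2R)-13-acetoxy-2-hydroxy-8α-methacryloyloxygermacra-1(10)E,4E,7(11)-trien-6α,12-olide
Product: 22 (2R,6R,8S)-2,13-diacetoxy-8-methacryloyloxygermacra-1(10)E,4E,7(11)-trien-6,12-olide (CNP0309304.1)
Conditions: Ac2O, pyridine, 4-(dimethylamino)pyridine (cat.), CH2Cl2, 0 °C
Reagents that add atoms: acetic anhydride, CC(=O)OC(C)=O
Why: Acetylation of a secondary allylic alcohol under mild basic conditions, with retention at C2 and no acid that could trigger transannular cyclisation.

## Compound list

1 | α-santonin (3-oxoeudesma-1,4-dien-6α,12-olide, 11βH) | C[C@H]1[C@@H]2CC[C@]3(C=CC(=O)C(=C3[C@H]2OC1=O)C)C | starting material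
2 | 11β-(phenylselanyl)santonin (C13 methyl α) | C[C@@]1([Se]c4ccccc4)[C@@H]2CC[C@]3(C=CC(=O)C(=C3[C@H]2OC1=O)C)C | intermediate
3 | selenoxide of 2 (not isolated) | C[C@@]1([Se](=O)c4ccccc4)[C@@H]2CC[C@]3(C=CC(=O)C(=C3[C@H]2OC1=O)C)C | intermediate
4 | 11,13-dehydrosantonin (3-oxoeudesma-1,4,11(13)-trien-6α,12-olide) | C=C1[C@@H]2CC[C@]3(C=CC(=O)C(=C3[C@H]2OC1=O)C)C | intermediate
5 | 11β,13-dihydroxy-3-oxoeudesma-1,4-dien-6α,12-olide | OC[C@@]1(O)[C@@H]2CC[C@]3(C=CC(=O)C(=C3[C@H]2OC1=O)C)C | intermediate
6 | 13-acetoxy-11β-hydroxy-3-oxoeudesma-1,4-dien-6α,12-olide | CC(=O)OC[C@@]1(O)[C@@H]2CC[C@]3(C=CC(=O)C(=C3[C@H]2OC1=O)C)C | intermediate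
7 | 13-acetoxy-11β-hydroxy-3-oxoeudesm-4-en-6α,12-olide | CC(=O)OC[C@@]1(O)[C@@H]2CC[C@@]3(C)CCC(=O)C(C)=C3[C@H]2OC1=O | intermediate
8 | 13-acetoxy-3β,11β-dihydroxyeudesm-4-en-6α,12-olide | CC(=O)OC[C@@]1(O)[C@@H]2CC[C@@]3(C)CC[C@H](O)C(C)=C3[C@H]2OC1=O | intermediate
9 | 3α-[N-amino-N-(2-nitrobenzenesulfonyl)amino] derivative of 8 (hydroxyl replaced with inversion; not isolated) | CC(=O)OC[C@@]1(O)[C@@H]2CC[C@@]3(C)CC[C@@H](N(N)S(=O)(=O)c4ccccc4[N+](=O)[O-])C(C)=C3[C@H]2OC1=O | intermediate
10 | 3α-diazenyl-13-acetoxy-11β-hydroxyeudesm-4-en-6α,12-olide (not isolated) | CC(=O)OC[C@@]1(O)[C@@H]2CC[C@@]3(C)CC[C@@H](N=N)C(C)=C3[C@H]2OC1=O | intermediate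
11 | 13-acetoxy-11β-hydroxy-5αH-eudesm-3-en-6α,12-olide | CC(=O)OC[C@@]1(O)[C@@H]2CC[C@@]3(C)CCC=C(C)[C@@H]3[C@H]2OC1=O | intermediate
12 | 13-acetoxy-11β-hydroxy-2-oxo-5αH-eudesm-3-en-6α,12-olide | CC(=O)OC[C@@]1(O)[C@@H]2CC[C@@]3(C)CC(=O)C=C(C)[C@@H]3[C@H]2OC1=O | intermediate
13 | 11-O-chlorosulfite of 12 (not isolated) | CC(=O)OC[C@@]1(OS(=O)Cl)[C@@H]2CC[C@@]3(C)CC(=O)C=C(C)[C@@H]3[C@H]2OC1=O | intermediate
14 | 13-acetoxy-2-oxo-5αH-eudesma-3,7(11)-dien-6α,12-olide | CC(=O)OCC1=C2CC[C@@]3(C)CC(=O)C=C(C)[C@@H]3[C@H]2OC1=O | intermediate
15 | 13-acetoxy-8β-hydroxy-2-oxo-5αH-eudesma-3,7(11)-dien-6α,12-olide | CC(=O)OCC1=C2[C@H](O)C[C@@]3(C)CC(=O)C=C(C)[C@@H]3[C@H]2OC1=O | intermediate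
16 | methacrylic acid | C=C(C)C(=O)O | starting material
17 | 13-acetoxy-8α-methacryloyloxy-2-oxo-5αH-eudesma-3,7(11)-dien-6α,12-olide | C=C(C)C(=O)O[C@H]1C[C@@]2(C)CC(=O)C=C(C)[C@@H]2[C@H]3OC(=O)C(COC(C)=O)=C13 | intermediate
18 | 13-acetoxy-8α-methacryloyloxy-2-triethylsilyloxy-5αH-eudesma-1,3,7(11)-trien-6α,12-olide (key-step precursor) | C=C(C)C(=O)O[C@H]1C[C@@]2(C)C=C(O[Si](CC)(CC)CC)C=C(C)[C@@H]2[C@H]3OC(=O)C(COC(C)=O)=C13 | intermediate
19 | 13-acetoxy-8α-methacryloyloxy-2-triethylsilyloxygermacra-1(10),2,4,7(11)-tetraen-6α,12-olide (C1=C10 and C4=C5 E; C1 and C4 cis across C2=C3; key-step product) | C=C(C)C(=O)O[C@H]1C/C(C)=C/C(O[Si](CC)(CC)CC)=C\C(C)=C\[C@H]2OC(=O)C(COC(C)=O)=C12 | intermediate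
20 | 13-acetoxy-8α-methacryloyloxy-2-oxogermacra-1(10)E,4E,7(11)-trien-6α,12-olide | C=C(C)C(=O)O[C@H]1C/C(C)=C/C(=O)C/C(C)=C/[C@H]2OC(=O)C(COC(C)=O)=C12 | intermediate
21 | (2R)-13-acetoxy-2-hydroxy-8α-methacryloyloxygermacra-1(10)E,4E,7(11)-trien-6α,12-olide | C=C(C)C(=O)O[C@H]1C/C(C)=C/[C@H](O)C/C(C)=C/[C@H]2OC(=O)C(COC(C)=O)=C12 | intermediate
22 | (2R,6R,8S)-2,13-diacetoxy-8-methacryloyloxygermacra-1(10)E,4E,7(11)-trien-6,12-olide | C=C(C)C(=O)O[C@H]1C/C(C)=C/[C@H](OC(C)=O)C/C(C)=C/[C@H]2OC(=O)C(COC(C)=O)=C12 | target

## Step count and least certain steps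

Total: 16 steps. Longest linear sequence: 16 steps, from α-santonin 1 (methacrylic acid 16 is bought).

**Step 13 (key step).** The opening may stall at an unfavourable photostationary mixture, the triene may reclose thermally while the cold solution is handled, and excitation may be diverted into cycloaddition or polymerisation of the methacrylate. The fallback takes the methacrylate out of the photolysis; it sets out from 15 and comes back at 20. Alcohol 15 is treated with Et3SiOTf (2.2 equiv) and Et3N at −78 °C to give the bis-silyl compound, 8β-triethylsilyloxy-2-triethylsilyloxy diene F1. Irradiation as in step 13 gives the bis-silyl triene F2. Buffered Bu4NF/AcOH removes both silyl groups to give the 8β-hydroxy dienone F3. Mitsunobu esterification of F3 with methacrylic acid 16 (PPh3, diisopropyl azodicarboxylate) inverts C8 and gives 20.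

**Step 12.** Silyl transfer to the butenolide carbonyl would form a 2-silyloxyfuran and lose the C6 configuration; deprotonation at C15 or C5 instead of C1 is the second risk. The fallback activates only the ketone; it sets out from 17 and comes back at 20. Base-free ketalisation (MeOSiMe3, catalytic Me3SiOTf, CH2Cl2, −78 °C) gives the dimethyl ketal F4. Me3SiOTf with iPr2NEt then ionises the ketal alone and eliminates methanol to give the 2-methoxy-1,3-diene F5. Irradiation as in step 13 gives the methoxy triene F6, and cold dilute aqueous oxalic acid in THF hydrolyses the enol ether to 20.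

**Step 10.** The ene reaction may be slow on the electron-poor olefin, oxidation may be diverted to C1 next to the ring-A ketone, to the γ-positions of the enone or to C6–H, and over-oxidation to the 8-ketone may occur. The fallback replaces hydroxylation by oxidation to the ketone and reduction; it sets out from 14 and comes back at 15. Radical γ-oxidation with dirhodium tetrakis(caprolactamate), Rh2(cap)4, and tert-butyl hydroperoxide gives the 2,8-dione F7. Luche reduction (NaBH4, CeCl3·7H2O, −78 °C) reduces both ketones from the α face to the 2β,8β-diol F8. 2,3-Dichloro-5,6-dicyano-1,4-benzoquinone then re-oxidises only the ring-A allylic alcohol, next to the electron-rich olefin, to give 15.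

**Step 11.** The activated axial oxygen may be lost by E2 elimination with the antiperiplanar H9 to a dienolide, or substitution may stall at the hindered carbinol. The fallback separates inversion from introduction of the acyl group; it sets out from 15 and comes back at 17. Mitsunobu reaction with the smaller and more acidic chloroacetic acid gives the 8α-chloroacetate F9. Thiourea with NaHCO3 in ethanol removes the chloroacetyl group selectively to give the 8α-alcohol F10. Methacryloyl chloride with Et3N and catalytic 4-(dimethylamino)pyridine gives 17. Should step 10 deliver the 8α-alcohol directly, that material enters the route through this last acylation.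

**Step 7.** Activation of the hindered allylic alcohol next to the fully substituted C4 may end in elimination to a diene or in allylic transposition of the nucleophile, with loss of the stereospecific hydrogen delivery. The fallback is a palladium-mediated hydride transfer; it sets out from 8 and comes back at 11. Formylation of the secondary alcohol (formic acid, N,N′-dicyclohexylcarbodiimide) gives the 3β-formate F11. Pd(OAc)2 with PBu3 in THF displaces the formate with inversion, and the hydride formed by loss of CO2 is delivered from the metal to the α face of C5, giving 11.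

**Step 15.** The facial bias of the ten-membered ring may override the catalyst and give the wrong C2 epimer, or 1,4-reduction may compete. If the ring's own bias is toward the (2S)-alcohol, the fallback uses it; it sets out from 20 and comes back at 22. Luche reduction under substrate control gives the (2S)-alcohol F12, and Mitsunobu reaction of F12 with acetic acid (PPh3, diisopropyl azodicarboxylate) installs the acetate with inversion, giving 22 directly.

## Further compounds

F1 | step 13 | 13-acetoxy-2,8β-bis(triethylsilyloxy)-5αH-eudesma-1,3,7(11)-trien-6α,12-olide | CC[Si](CC)(CC)O[C@@H]1C[C@@]2(C)C=C(O[Si](CC)(CC)CC)C=C(C)[C@@H]2[C@H]3OC(=O)C(COC(C)=O)=C13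
F2 | step 13 | 13-acetoxy-2,8β-bis(triethylsilyloxy)germacra-1(10),2,4,7(11)-tetraen-6α,12-olide | CC[Si](CC)(CC)O[C@@H]1C/C(C)=C/C(O[Si](CC)(CC)CC)=C\C(C)=C\[C@H]2OC(=O)C(COC(C)=O)=C12
F3 | step 13 | 13-acetoxy-8β-hydroxy-2-oxogermacra-1(10)E,4E,7(11)-trien-6α,12-olide | O[C@@H]1C/C(C)=C/C(=O)C/C(C)=C/[C@H]2OC(=O)C(COC(C)=O)=C12
F4 | step 12 | 13-acetoxy-2,2-dimethoxy-8α-methacryloyloxy-5αH-eudesma-3,7(11)-dien-6α,12-olide | C=C(C)C(=O)O[C@H]1C[C@@]2(C)CC(OC)(OC)C=C(C)[C@@H]2[C@H]3OC(=O)C(COC(C)=O)=C13
F5 | step 12 | 13-acetoxy-2-methoxy-8α-methacryloyloxy-5αH-eudesma-1,3,7(11)-trien-6α,12-olide | C=C(C)C(=O)O[C@H]1C[C@@]2(C)C=C(OC)C=C(C)[C@@H]2[C@H]3OC(=O)C(COC(C)=O)=C13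
F6 | step 12 | 13-acetoxy-2-methoxy-8α-methacryloyloxygermacra-1(10),2,4,7(11)-tetraen-6α,12-olide | C=C(C)C(=O)O[C@H]1C/C(C)=C/C(OC)=C\C(C)=C\[C@H]2OC(=O)C(COC(C)=O)=C12
F7 | step 10 | 13-acetoxy-2,8-dioxo-5αH-eudesma-3,7(11)-dien-6α,12-olide | CC(=O)OCC1=C2C(=O)C[C@@]3(C)CC(=O)C=C(C)[C@@H]3[C@H]2OC1=O
F8 | step 10 | 13-acetoxy-2β,8β-dihydroxy-5αH-eudesma-3,7(11)-dien-6α,12-olide | CC(=O)OCC1=C2[C@H](O)C[C@@]3(C)C[C@H](O)C=C(C)[C@@H]3[C@H]2OC1=O
F9 | step 11 | 13-acetoxy-8α-chloroacetoxy-2-oxo-5αH-eudesma-3,7(11)-dien-6α,12-olide | ClCC(=O)O[C@H]1C[C@@]2(C)CC(=O)C=C(C)[C@@H]2[C@H]3OC(=O)C(COC(C)=O)=C13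
F10 | step 11 | 13-acetoxy-8α-hydroxy-2-oxo-5αH-eudesma-3,7(11)-dien-6α,12-olide | O[C@H]1C[C@@]2(C)CC(=O)C=C(C)[C@@H]2[C@H]3OC(=O)C(COC(C)=O)=C13
F11 | step 7 | 13-acetoxy-3β-formyloxy-11β-hydroxyeudesm-4-en-6α,12-olide | CC(=O)OC[C@@]1(O)[C@@H]2CC[C@@]3(C)CC[C@H](OC=O)C(C)=C3[C@H]2OC1=O
F12 | step 15 | (2S)-13-acetoxy-2-hydroxy-8α-methacryloyloxygermacra-1(10)E,4E,7(11)-trien-6α,12-olide | C=C(C)C(=O)O[C@H]1C/C(C)=C/[C@@H](O)C/C(C)=C/[C@H]2OC(=O)C(COC(C)=O)=C12
A1 | alternative 1 | tris-silylated bicyclic core (8-O-triethylsilyl, 2,13-bis-O-tert-butyldimethylsilyl) | CC[Si](CC)(CC)O[C@H]1C/C(C)=C/[C@H](O[Si](C)(C)C(C)(C)C)C/C(C)=C/[C@H]2OC(=O)C(CO[Si](C)(C)C(C)(C)C)=C12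
A2 | alternative 1 | acyclic ynal, (2E,6E)-dienal with C7≡C11 alkyne and three silyl ethers | O=C/C=C(\C)C[C@@H](O[Si](C)(C)C(C)(C)C)/C=C(\C)C[C@H](O[Si](CC)(CC)CC)C#CCO[Si](C)(C)C(C)(C)C
A3 | alternative 2 | protected bicyclic core with C8 4-methoxybenzyl ether | COc1ccc(CO[C@H]2C/C(C)=C/[C@H](O[Si](C)(C)C(C)(C)C)C/C(C)=C/[C@H]3OC(=O)C(CO[Si](C)(C)C(C)(C)C)=C23)cc1
A4 | alternative 2 | butenolide N-acyloxyphthalimide carrying the C10 alkenyl iodide | COc1ccc(CO[C@@H](CC(=O)ON2C(=O)c3ccccc3C2=O)C2=C(CO[Si](C)(C)C(C)(C)C)C(=O)O[C@@H]2/C=C(\C)C[C@@H](O[Si](C)(C)C(C)(C)C)/C=C(\C)I)cc1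
A5 | alternative 3 | ten-membered butenolide with free C8 alcohol | O[C@H]1C/C(C)=C/[C@H](O[Si](C)(C)C(C)(C)C)C/C(C)=C/[C@H]2OC(=O)C(CO[Si](C)(C)C(C)(C)C)=C12
A6 | alternative 3 | β-bromobutenolide with C8 aldehyde side chain | O=CC/C(C)=C/[C@H](O[Si](C)(C)C(C)(C)C)C/C(C)=C/[C@H]1OC(=O)C(CO[Si](C)(C)C(C)(C)C)=C1Br
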